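## Retrosynthetic overview
1. Two MOM ethers are removed last. The C2–aryl bond and the only stereocentre come from a Rh(I)/chiral diphosphine 1,4-addition of a chromanylboronic acid to an 8-prenyl-5,7-bis(MOM)chromone, which joins the fragments in the penultimate step.
2. Ring C of the chromone comes from a 3-prenylsalicylaldehyde by Cp*Rh(III) formyl C–H activation/annulation with a formyl sulfoxonium ylide as the C2–C3 synthon (new reaction).
3. The salicylaldehyde comes from resorcinol: MOM protection, Ir C–H borylation/oxidation (gives O1), Pd O-tert-prenylation and Claisen rearrangement (gives the C8 prenyl), then Mg-mediated ortho-formylation (gives C4).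
4. The boronic acid comes from 4-bromophenol and isoprene (chroman ring), then Br/Li/B exchange. The side reagents come from 2-methylbut-3-en-2-ol and from Me3S(O)I plus ethyl formate.
5. Ring order: both benzene rings are bought. The dimethylchroman ring closes in the side branch and ring C closes in the annulation. C2 is set afterwards.

Assumption: a one-pot sequence counts as one step, and mediators recovered unchanged after work-up (MgCl2/Et3N in step 6, buffer in step 2, carboxylate additives in step 8) are treated like catalysts.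

## Route

Step 1
Reactants: 1 resorcinol (benzene-1,3-diol)
Product: 2 1,3-bis(methoxymethoxy)benzene
Conditions: MOMCl (2.6 equiv), i-Pr2NEt (3 equiv), CH2Cl2, 0 °C to rt
Reagents that add atoms: chloromethyl methyl ether, COCCl
Why: Base-mediated O-alkylation (MOM acetal protection) of both phenols gives groups that survive the later Ir, Pd, Mg and Rh steps and leave under mild acid.

Step 2
Reactants: 2 1,3-bis(methoxymethoxy)benzene
Product: 4 3,5-bis(methoxymethoxy)phenol, via aryl pinacol boronate 3 (not isolated)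
Conditions: [Ir(OMe)(cod)]2 (1 mol %), dtbpy (2 mol %), HBpin (1.5 equiv), THF, 80 °C; then 30% aq H2O2, NaHCO3 buffer, 0 °C to rt
Reagents that add atoms: pinacolborane, B1OC(C)(C)C(C)(C)O1 (boryl group of 3); hydrogen peroxide, OO
Why: Sterically governed Ir-catalysed aromatic C–H borylation reaches the only C–H without an ortho substituent (C5), and peroxide oxidation of the C–B bond (1,2-aryl shift) installs the third oxygen as the only free phenol, the future O1.

Step 3
Reactants: 5 2-methylbut-3-en-2-ol
Product: 7 methyl 2-methylbut-3-en-2-yl carbonate, via lithium alkoxide 6 (not isolated)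
Conditions: n-BuLi (1.05 equiv), THF, −78 °C; ClCO2Me, −78 to 0 °C
Reagents that add atoms: methyl chloroformate, COC(=O)Cl; n-butyllithium, [Li]CCCC (lithium of 6 only)
Why: O-acylation of the tertiary lithium alkoxide with a chloroformate gives the allylic carbonate needed for π-allyl chemistry.

Step 4
Reactants: 4 3,5-bis(methoxymethoxy)phenol; 7 methyl 2-methylbut-3-en-2-yl carbonate
Product: 8 1,3-bis(methoxymethoxy)-5-[(2-methylbut-3-en-2-yl)oxy]benzene
Conditions: Pd(PPh3)4 (2 mol %), THF, 0 to 5 °C
Reagents that add atoms: none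
Why: In this Tsuji–Trost allylic etherification, decarboxylative ionisation gives the 1,1-dimethyl-π-allyl-Pd and methoxide, and the resulting phenoxide attacks the more substituted terminus under kinetic control at low temperature to give the tertiary (reverse-prenyl) ether.

Step 5
Reactants: 8 1,3-bis(methoxymethoxy)-5-[(2-methylbut-3-en-2-yl)oxy]benzene
Product: 10 3,5-bis(methoxymethoxy)-2-(3-methylbut-2-en-1-yl)phenol, via ortho-dienone 9 (not isolated)
Conditions: PhNEt2, 130 °C
Reagents that add atoms: none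
Why: The aromatic Claisen rearrangement ([3,3] with allyl inversion) turns the 1,1-dimethylallyl ether into a linear prenyl group on the ortho carbon; the two ortho positions are equivalent, so one isomer forms, and the basic solvent prevents acid-induced chroman closure.

Step 6
Reactants: 10 3,5-bis(methoxymethoxy)-2-(3-methylbut-2-en-1-yl)phenol
Product: 12 2-hydroxy-4,6-bis(methoxymethoxy)-3-(3-methylbut-2-en-1-yl)benzaldehyde, via salicyl alcohol 11 (not isolated)
Conditions: anhydrous MgCl2 (2 equiv), Et3N (4 equiv), (CH2O)n (6 equiv), MeCN, 80 °C; citric acid work-up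
Reagents that add atoms: paraformaldehyde (as formaldehyde), C=O
Why: In the Casnati–Skattebøl ortho-formylation the magnesium phenoxide delivers formaldehyde only to the free ortho carbon, a second formaldehyde oxidises the benzylic alkoxide by hydride transfer, and the prenyl alkene is untouched.

Step 7
Reactants: 13 trimethylsulfoxonium iodide; 14 ethyl formate
Product: 16 2-[dimethyl(oxo)-λ6-sulfanylidene]acetaldehyde, via dimethylsulfoxonium methylide 15 (not isolated)
Conditions: 13 (3 equiv), KOt-Bu (3 equiv), THF, reflux; then 14 (1 equiv), 0 °C to rt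
Reagents that add atoms: none
Why: C-formylation of the Corey–Chaykovsky methylide by an ester follows the standard acylation route to carbonyl-stabilised sulfoxonium ylides (the sulfur counterpart of making Ph3P=CHCHO from Ph3P=CH2 and ethyl formate), and the push–pull product is not attacked further.

Step 8
Reactants: 12 2-hydroxy-4,6-bis(methoxymethoxy)-3-(3-methylbut-2-en-1-yl)benzaldehyde; 16 2-[dimethyl(oxo)-λ6-sulfanylidene]acetaldehyde
Product: 19 5,7-bis(methoxymethoxy)-8-(3-methylbut-2-en-1-yl)-4H-chromen-4-one, via beta-ketoaldehyde 17 (not isolated), via lactol 18 (not isolated)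
Conditions: [Cp*RhCl2]2 (2.5 mol %), AgSbF6 (10 mol %), CsOAc (30 mol %), PivOH (0.5 equiv), 4 Å MS, ClCH2CH2Cl, 80 °C
Reagents that add atoms: none
Why: Proposed new method: the Cp*Rh(III) carboxylate binds the phenoxide of 12 and cleaves the neighbouring formyl C–H by concerted metalation–deprotonation to a five-membered acyl rhodacycle; the ylide carbon of 16 adds to Rh and expels DMSO to give a Rh formyl-carbene; 1,1-migratory insertion of the acyl group forms the C3–C4 bond; protodemetalation by PivOH releases beta-ketoaldehyde 17, whose only free phenol (next to the prenyl group) adds to the aldehyde (lactol 18) and loses water to close ring C; the closest known reaction type is the Cp*Rh(III) formyl C–H activation/annulation of salicylaldehydes with α-aroyl or α-alkanoyl sulfoxonium ylides to 2-substituted chromones, whereas a formyl ylide as a C2–C3 synthon for 2,3-unsubstituted chromones has not been shown.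

Step 9
Reactants: 20 4-bromophenol; 21 isoprene
Product: 23 6-bromo-2,2-dimethylchromane, via 4-bromo-2-prenylphenol 22 (not isolated)
Conditions: AgOTf (5 mol %), 21 (2 equiv), ClCH2CH2Cl, rt to 40 °C
Reagents that add atoms: none
Why: Acid-type catalysed Friedel–Crafts ortho-prenylation (the para position is blocked by Br) is followed by Markovnikov intramolecular hydroalkoxylation of the trisubstituted alkene, which closes the 2,2-dimethylchroman ring.

Step 10
Reactants: 23 6-bromo-2,2-dimethylchromane
Product: 26 (2,2-dimethylchroman-6-yl)boronic acid, via aryllithium 24 (not isolated), via lithium triisopropoxyborate 25 (not isolated)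
Conditions: n-BuLi (1.1 equiv), THF, −78 °C; B(Oi-Pr)3, −78 °C to rt; 1 M HCl
Reagents that add atoms: triisopropyl borate, CC(C)OB(OC(C)C)OC(C)C; water, O; n-butyllithium, [Li]CCCC (lithium of 24 and 25 only)
Why: Bromine–lithium exchange, electrophilic borylation and hydrolysis form the standard route to an arylboronic acid, and the substrate carries no competing functionality.

Step 11
Reactants: 19 5,7-bis(methoxymethoxy)-8-(3-methylbut-2-en-1-yl)-4H-chromen-4-one; 26 (2,2-dimethylchroman-6-yl)boronic acid
Product: 27 (2S)-2-(2,2-dimethylchroman-6-yl)-5,7-bis(methoxymethoxy)-8-(3-methylbut-2-en-1-yl)chroman-4-one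
Conditions: [RhCl(C2H4)2]2 (1.5 mol %), (S)-MeO-F12-BIPHEP [(S)-2,2'-bis{bis(3,4,5-trifluorophenyl)phosphino}-6,6'-dimethoxybiphenyl] (3.3 mol %), aq KOH (10 mol %), 26 (2 equiv), toluene/H2O 10:1, 25 °C
Reagents that add atoms: none
Why: In this Hayashi–Miyaura asymmetric 1,4-addition, transmetalation gives aryl-Rh(I), enantio-determining carbometalation of C2=C3 places the aryl on the Re face of C2 (same sense as (S)-biaryl diphosphine with 2-cyclohexenone, giving 2S; the (R)-ligand is used if the sense proves opposite), and hydrolysis of the oxa-π-allyl-Rh gives the flavanone, with the electron-poor ligand and nearly neutral biphasic medium suppressing 1,2-addition and ring opening.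

Step 12
Reactants: 27 (2S)-2-(2,2-dimethylchroman-6-yl)-5,7-bis(methoxymethoxy)-8-(3-methylbut-2-en-1-yl)chroman-4-one
Product: 28 Euchrenone a16, (2S)-2-(2,2-dimethylchroman-6-yl)-5,7-dihydroxy-8-(3-methylbut-2-en-1-yl)chroman-4-one
Conditions: 3 M aq HCl/MeOH (1:5), 45 °C, 1–2 h; neutral work-up, no base
Reagents that add atoms: none
Why: Acid-catalysed acetal exchange removes both aryl MOM ethers under conditions commonly used for prenylated flavanones, and avoiding base prevents retro-oxa-Michael opening, so the 2S centre is kept.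

## Compound list
1 | resorcinol (benzene-1,3-diol) | Oc1cccc(O)c1 | starting material
2 | 1,3-bis(methoxymethoxy)benzene | COCOc1cccc(OCOC)c1 | intermediate
3 | 2-[3,5-bis(methoxymethoxy)phenyl]-4,4,5,5-tetramethyl-1,3,2-dioxaborolane | COCOc1cc(OCOC)cc(B2OC(C)(C)C(C)(C)O2)c1 | intermediate (not isolated)
4 | 3,5-bis(methoxymethoxy)phenol | COCOc1cc(O)cc(OCOC)c1 | intermediate
5 | 2-methylbut-3-en-2-ol | C=CC(C)(C)O | starting material
6 | lithium 2-methylbut-3-en-2-olate | [Li+].[O-]C(C)(C)C=C | intermediate (not isolated)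
7 | methyl 2-methylbut-3-en-2-yl carbonate | C=CC(C)(C)OC(=O)OC | intermediate
8 | 1,3-bis(methoxymethoxy)-5-[(2-methylbut-3-en-2-yl)oxy]benzene | C=CC(C)(C)Oc1cc(OCOC)cc(OCOC)c1 | intermediate
9 | 3,5-bis(methoxymethoxy)-6-(3-methylbut-2-en-1-yl)cyclohexa-2,4-dien-1-one (racemic) | O=C1C=C(OCOC)C=C(OCOC)C1CC=C(C)C | intermediate (not isolated)
10 | 3,5-bis(methoxymethoxy)-2-(3-methylbut-2-en-1-yl)phenol | CC(C)=CCc1c(O)cc(OCOC)cc1OCOC | intermediate
11 | 2-(hydroxymethyl)-3,5-bis(methoxymethoxy)-6-(3-methylbut-2-en-1-yl)phenol | CC(C)=CCc1c(O)c(CO)c(OCOC)cc1OCOC | intermediate (not isolated)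
12 | 2-hydroxy-4,6-bis(methoxymethoxy)-3-(3-methylbut-2-en-1-yl)benzaldehyde | CC(C)=CCc1c(O)c(C=O)c(OCOC)cc1OCOC | intermediate
13 | trimethylsulfoxonium iodide | C[S+](C)(C)=O.[I-] | starting material
14 | ethyl formate | CCOC=O | starting material
15 | dimethylsulfoxonium methylide | [CH2-][S+](C)(C)=O | intermediate (not isolated)
16 | 2-[dimethyl(oxo)-λ6-sulfanylidene]acetaldehyde | CS(C)(=O)=CC=O | intermediate
17 | 3-[2-hydroxy-4,6-bis(methoxymethoxy)-3-(3-methylbut-2-en-1-yl)phenyl]-3-oxopropanal | CC(C)=CCc1c(O)c(C(=O)CC=O)c(OCOC)cc1OCOC | intermediate (not isolated)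
18 | 2-hydroxy-5,7-bis(methoxymethoxy)-8-(3-methylbut-2-en-1-yl)chroman-4-one (racemic lactol) | CC(C)=CCc1c(OCOC)cc(OCOC)c2c1OC(O)CC2=O | intermediate (not isolated)
19 | 5,7-bis(methoxymethoxy)-8-(3-methylbut-2-en-1-yl)-4H-chromen-4-one | CC(C)=CCc1c(OCOC)cc(OCOC)c2c1OC=CC2=O | intermediate
20 | 4-bromophenol | Oc1ccc(Br)cc1 | starting material
21 | isoprene (2-methylbuta-1,3-diene) | C=CC(C)=C | starting material
22 | 4-bromo-2-(3-methylbut-2-en-1-yl)phenol | CC(C)=CCc1cc(Br)ccc1O | intermediate (not isolated)
23 | 6-bromo-2,2-dimethylchromane | CC1(C)CCc2cc(Br)ccc2O1 | intermediate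
24 | (2,2-dimethylchroman-6-yl)lithium | [Li]c1ccc2c(c1)CCC(C)(C)O2 | intermediate (not isolated)
25 | lithium (2,2-dimethylchroman-6-yl)triisopropoxyborate | CC(C)O[B-](OC(C)C)(OC(C)C)c1ccc2c(c1)CCC(C)(C)O2.[Li+] | intermediate (not isolated)
26 | (2,2-dimethylchroman-6-yl)boronic acid | CC1(C)CCc2cc(B(O)O)ccc2O1 | intermediate
27 | (2S)-2-(2,2-dimethylchroman-6-yl)-5,7-bis(methoxymethoxy)-8-(3-methylbut-2-en-1-yl)chroman-4-one | CC(C)=CCc1c(OCOC)cc(OCOC)c2c1O[C@H](c1ccc3c(c1)CCC(C)(C)O3)CC2=O | intermediate
28 | Euchrenone a16, (2S)-2-(2,2-dimethylchroman-6-yl)-5,7-dihydroxy-8-(3-methylbut-2-en-1-yl)chroman-4-one | CC(C)=CCc1c(O)cc(O)c2c1O[C@H](c1ccc3c(c1)CCC(C)(C)O3)CC2=O | target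

## Step count
Total step count: 12.
Longest linear sequence: 8 (steps 1, 2, 4, 5, 6, 8, 11, 12).

## Three steps most likely to fail

**Step 8 (proposed new annulation).**
- The formyl ylide may bind or decompose on cationic Rh(III).
- Intermediate 17 may deformylate, and lactol 18 may dehydrate slowly.
- Traces of strong acid from the silver salt could nick the MOM groups.
- The prenyl alkene could compete for the metal.

The fallback uses known chemistry only. It sets out from 12 and comes back at 19. Ethynylmagnesium bromide (3 equiv, THF, 0 °C) adds to the aldehyde to give 2-(1-hydroxyprop-2-yn-1-yl)-3,5-bis(methoxymethoxy)-6-(3-methylbut-2-en-1-yl)phenol F1. MnO2 (CH2Cl2, rt) oxidises it to 1-[2-hydroxy-4,6-bis(methoxymethoxy)-3-(3-methylbut-2-en-1-yl)phenyl]prop-2-yn-1-one F2. DMAP-catalysed 6-endo oxa-Michael cyclisation of this o-alkynoylphenol then gives 19.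

**Step 11 (asymmetric 1,4-addition).**
- The 5,7-dialkoxy chromone is an electron-rich, poor acceptor.
- The electron-rich boronic acid can protodeboronate.
- Any ring opening would erode the ee.

The fallback drops the chromone disconnection. It sets out from 12 and 23 and comes back at 27.
- MeMgBr (2.5 equiv, THF, 0 °C) converts 12 into 2-(1-hydroxyethyl)-3,5-bis(methoxymethoxy)-6-(3-methylbut-2-en-1-yl)phenol F3.
- MnO2 oxidises F3 to 1-[2-hydroxy-4,6-bis(methoxymethoxy)-3-(3-methylbut-2-en-1-yl)phenyl]ethanone F4.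
- Separately, 23 is lithiated (n-BuLi, −78 °C) and quenched with DMF to give 2,2-dimethylchroman-6-carbaldehyde F5.
- Claisen–Schmidt condensation of F4 and F5 (KOH, EtOH, rt) gives (E)-3-(2,2-dimethylchroman-6-yl)-1-[2-hydroxy-4,6-bis(methoxymethoxy)-3-(3-methylbut-2-en-1-yl)phenyl]prop-2-en-1-one F6.
- F6 has a single free ortho phenol, so cyclisation (NaOAc, EtOH, reflux) gives only the 8-prenyl isomer, racemic 2-(2,2-dimethylchroman-6-yl)-5,7-bis(methoxymethoxy)-8-(3-methylbut-2-en-1-yl)chroman-4-one F7.
- Noyori–Ikariya transfer-hydrogenative kinetic resolution ([Cp*RhCl((R,R)-TsDPEN)], HCO2H/Et3N, EtOAc, rt, about 52% conversion) reduces the 2R enantiomer to (2R,4R)-2-(2,2-dimethylchroman-6-yl)-5,7-bis(methoxymethoxy)-8-(3-methylbut-2-en-1-yl)chroman-4-ol F8. It leaves 27 in high ee, and the two are separated by chromatography.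

**Step 4 (Pd O-tert-prenylation).**
- The tertiary ether can re-ionise to the linear prenyl ether.
- The phloroglucinol-type ring can be C-allylated.
- The product is acid-labile on silica.

The fallback avoids π-allyl chemistry. It sets out from 4 and comes back at 8. Cu-catalysed O-alkylation with 3-chloro-3-methylbut-1-yne (CuCl2·2H2O cat., DBU, MeCN, 0 °C) gives 1,3-bis(methoxymethoxy)-5-[(2-methylbut-3-yn-2-yl)oxy]benzene F9. Lindlar semihydrogenation (H2, Pd/CaCO3–Pb, quinoline, EtOAc) then gives 8.

## Further compounds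
F1 | step 8 | 2-(1-hydroxyprop-2-yn-1-yl)-3,5-bis(methoxymethoxy)-6-(3-methylbut-2-en-1-yl)phenol (racemic) | CC(C)=CCc1c(O)c(C(O)C#C)c(OCOC)cc1OCOC
F2 | step 8 | 1-[2-hydroxy-4,6-bis(methoxymethoxy)-3-(3-methylbut-2-en-1-yl)phenyl]prop-2-yn-1-one | CC(C)=CCc1c(O)c(C(=O)C#C)c(OCOC)cc1OCOC
F3 | step 11 | 2-(1-hydroxyethyl)-3,5-bis(methoxymethoxy)-6-(3-methylbut-2-en-1-yl)phenol (racemic) | CC(C)=CCc1c(O)c(C(C)O)c(OCOC)cc1OCOC
F4 | step 11 | 1-[2-hydroxy-4,6-bis(methoxymethoxy)-3-(3-methylbut-2-en-1-yl)phenyl]ethanone | CC(C)=CCc1c(O)c(C(C)=O)c(OCOC)cc1OCOC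
F5 | step 11 | 2,2-dimethylchroman-6-carbaldehyde | CC1(C)CCc2cc(C=O)ccc2O1
F6 | step 11 | (E)-3-(2,2-dimethylchroman-6-yl)-1-[2-hydroxy-4,6-bis(methoxymethoxy)-3-(3-methylbut-2-en-1-yl)phenyl]prop-2-en-1-one | CC(C)=CCc1c(O)c(C(=O)/C=C/c2ccc3c(c2)CCC(C)(C)O3)c(OCOC)cc1OCOC
F7 | step 11 | racemic 2-(2,2-dimethylchroman-6-yl)-5,7-bis(methoxymethoxy)-8-(3-methylbut-2-en-1-yl)chroman-4-one | CC(C)=CCc1c(OCOC)cc(OCOC)c2c1OC(c1ccc3c(c1)CCC(C)(C)O3)CC2=O
F8 | step 11 | (2R,4R)-2-(2,2-dimethylchroman-6-yl)-5,7-bis(methoxymethoxy)-8-(3-methylbut-2-en-1-yl)chroman-4-ol | CC(C)=CCc1c(OCOC)cc(OCOC)c2c1O[C@@H](c1ccc3c(c1)CCC(C)(C)O3)C[C@H]2O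
F9 | step 4 | 1,3-bis(methoxymethoxy)-5-[(2-methylbut-3-yn-2-yl)oxy]benzene | C#CC(C)(C)Oc1cc(OCOC)cc(OCOC)c1
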